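**Plan**
1. Retrosynthetic cuts, in order: the benzyl groups on O5 and O7 and the methyl on O6; then O1–C8a (ring C); then C2–C3 (C2 from ethyl formate); then C4–C4a (acylation of pyrogallol by the ring B acetic acid).
2. Enabling feature: in ring A, C8a (which carries O1) is para to C6 (which carries oxygen), and both carbons ortho to C6 (C5 and C7) are oxygenated. Ring A is therefore a hydroquinone monoether, which a free C6 phenol with a C8a–H can reach by losing two electrons and two protons.
3. Forward order: rings A and B are bought intact and joined at C4–C4a. O7, O6 and O5 are then distinguished by their order of reactivity (benzyl, allyl, benzyl, then allyl off). C2 is added, ring C closes last at the anode, and O6-methylation and hydrogenolysis finish the route.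
4. Stereochemistry: the target has no stereocentre. The only stereo-element on the way is the Z-enol of 9, which is set by tautomeric equilibrium.

Key step: step 7

Remark: isoflavone numbering (O1, C2 … C8a; primed numbers for ring B) is used for the ring atoms of all intermediates. Compound 9 is drawn as its Z-enol, which equilibrates with the E-enol and the keto-aldehyde; only the Z form can cyclise.

Step 1
Reactants: 1 pyrogallol; 2 2-(2,3,4-trimethoxyphenyl)acetic acid
Product: 3 1-(2,3,4-trihydroxyphenyl)-2-(2,3,4-trimethoxyphenyl)ethan-1-one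
Conditions: BF3·OEt2 (solvent), 85 °C, N2; then aq. NaOAc
Reagents that add atoms: none
Why: Friedel–Crafts (Nencki-type) acylation of a free polyphenol by an arylacetic acid in BF3 etherate is the standard deoxybenzoin synthesis; pyrogallol reacts at C4 (ortho to one OH, para to another) much faster than the fully etherified ring B of 2, and the product ketone is deactivated towards a second acylation.

Step 2
Reactants: 3 1-(2,3,4-trihydroxyphenyl)-2-(2,3,4-trimethoxyphenyl)ethan-1-one
Product: 4 1-[4-(benzyloxy)-2,3-dihydroxyphenyl]-2-(2,3,4-trimethoxyphenyl)ethan-1-one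
Conditions: BnBr (1.0 equiv), NaHCO3, DMF, 40 °C, N2
Reagents that add atoms: benzyl bromide, BrCc1ccccc1
Why: Williamson etherification under acidity control: the hydrogen bond from the 2-OH holds the carbonyl coplanar with ring A, so the para 4-OH (future O7) is by far the most acidic and should be the only hydroxyl that NaHCO3 ionises, as in the classical partial alkylation of gallacetophenone-type ketones.

Step 3
Reactants: 4 1-[4-(benzyloxy)-2,3-dihydroxyphenyl]-2-(2,3,4-trimethoxyphenyl)ethan-1-one
Product: 5 1-[4-(benzyloxy)-2-hydroxy-3-(prop-2-en-1-yloxy)phenyl]-2-(2,3,4-trimethoxyphenyl)ethan-1-one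
Conditions: allyl bromide (1.1 equiv), K2CO3, acetone, reflux, N2
Reagents that add atoms: allyl bromide, C=CCBr
Why: Williamson etherification: the 3-OH is free while the 2-OH is locked in the hydrogen bond to the ketone, so mild base and about one equivalent of halide should alkylate O3 (future O6) only and place there a group orthogonal to benzyl.

Step 4
Reactants: 5 1-[4-(benzyloxy)-2-hydroxy-3-(prop-2-en-1-yloxy)phenyl]-2-(2,3,4-trimethoxyphenyl)ethan-1-one
Product: 6 1-[2,4-bis(benzyloxy)-3-(prop-2-en-1-yloxy)phenyl]-2-(2,3,4-trimethoxyphenyl)ethan-1-one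
Conditions: BnBr (1.3 equiv), K2CO3, DMF, 60 °C
Reagents that add atoms: benzyl bromide, BrCc1ccccc1
Why: Williamson etherification of the chelated phenol needs these more forcing conditions, under which the phenoxide rather than the much less acidic benzylic CH2 is the species alkylated; capping this oxygen (future O5) also shuts off the ordinary chromone closure through it.

Step 5
Reactants: 6 1-[2,4-bis(benzyloxy)-3-(prop-2-en-1-yloxy)phenyl]-2-(2,3,4-trimethoxyphenyl)ethan-1-one
Product: 7 1-[2,4-bis(benzyloxy)-3-hydroxyphenyl]-2-(2,3,4-trimethoxyphenyl)ethan-1-one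
Conditions: Pd(PPh3)4 (5 mol %), morpholine, THF, rt
Reagents that add atoms: none
Why: Tsuji–Trost-type deallylation: zerovalent palladium ionises the allyl aryl ether to a π-allyl complex that morpholine captures, which frees the future C6 phenol under neutral conditions and leaves the benzyl ethers, methyl ethers and ketone untouched.

Step 6
Reactants: 7 1-[2,4-bis(benzyloxy)-3-hydroxyphenyl]-2-(2,3,4-trimethoxyphenyl)ethan-1-one; 8 ethyl formate
Product: 9 (Z)-1-[2,4-bis(benzyloxy)-3-hydroxyphenyl]-3-hydroxy-2-(2,3,4-trimethoxyphenyl)prop-2-en-1-one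
Conditions: NaH (4 equiv), HCO2Et (excess), THF, 0 °C to rt, Ar; then cold 1 M HCl to pH 4
Reagents that add atoms: none
Why: Crossed Claisen condensation (C-formylation) of the deoxybenzoin enolate with non-enolisable ethyl formate is the classical way to install C2 of isoflavones; the phenoxide is a spectator (any aryl formate is cleaved on work-up), the benzyl on O5 prevents spontaneous cyclisation, and the product should settle as the hydrogen-bonded Z-enol.

Step 7
Reactants: 9 (Z)-1-[2,4-bis(benzyloxy)-3-hydroxyphenyl]-3-hydroxy-2-(2,3,4-trimethoxyphenyl)prop-2-en-1-one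
Product: 11 5,7-bis(benzyloxy)-6-hydroxy-3-(2,3,4-trimethoxyphenyl)-4H-chromen-4-one, via 8aH-chromene-4,6-dione tautomer 10 (not isolated)
Conditions: undivided cell, graphite anode, Pt cathode, constant current (2 mA cm−2, 2.1 F mol−1), Bu4NPF6 (0.1 M), 2,6-lutidine (2 equiv), dry HFIP (0.02 M in 9), rt, N2
Reagents that add atoms: none
Why: Proposed new method: at graphite the C6 phenol, enriched by the benzyloxy groups on C5 and C7, should lose two electrons and its proton (to 2,6-lutidine) at a lower potential than ring B or the acyl-conjugated enol, while HFIP stabilises the phenoxonium ion without trapping it and loosens the internal O–H···O=C4 hydrogen bond so that the enol oxygen can turn towards C8a. That oxygen adds to C8a, the para terminus of the cation, to give dienone 10, and loss of the C8a proton rearomatises ring A to 11 while the cathode discharges the protons as H2; should the enolate be oxidised first, addition of its oxygen-centred radical to C8a and a second electron transfer lead to the same 10. The closest known reactions are the anodic para-trapping of phenols by oxygen nucleophiles (quinone monoketals, spirodienone lactones) and the anodic dehydrogenative lactonisation of biaryl-2-carboxylic acids; closure of a pyranone onto the para C–H of a phenol has not been shown. Ring C closes in a 6-endo-trig sense (conjugate addition across C4a=C8a of the C5 oxocarbenium form), and no stereocentre remains because C8a of 10 becomes planar again. Site selectivity is needed between C8a and C5, both within reach of the tether: addition at C5 gives a mixed ketal that cannot aromatise and re-ionises by expelling the vinylogous carboxylate, so only the C8a adduct leaves the equilibrium, whereas carbon attack of the enol would need a four-membered ring and C6' of ring B has only one, twisted, para methoxy donor. Over-oxidation of 11 is held back by passing only about 2 F mol−1 at low current density in dry HFIP, where the oxidised product finds no nucleophile, and by the electron demand of the now coplanar C4 carbonyl and of O1 as a vinylogous ester oxygen; dilution disfavours intermolecular coupling of phenoxyl radicals.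

Step 8
Reactants: 11 5,7-bis(benzyloxy)-6-hydroxy-3-(2,3,4-trimethoxyphenyl)-4H-chromen-4-one
Product: 12 5,7-bis(benzyloxy)-6-methoxy-3-(2,3,4-trimethoxyphenyl)-4H-chromen-4-one
Conditions: MeI, K2CO3, dry acetone, reflux
Reagents that add atoms: iodomethane, CI
Why: Williamson methylation of the only free hydroxyl; K2CO3 in dry acetone should not open the pyranone ring.

Step 9
Reactants: 12 5,7-bis(benzyloxy)-6-methoxy-3-(2,3,4-trimethoxyphenyl)-4H-chromen-4-one
Product: 13 5,7-dihydroxy-6-methoxy-3-(2,3,4-trimethoxyphenyl)-4H-chromen-4-one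
Conditions: H2 (1 atm), Pd/C (10 wt %), EtOAc, rt, stopped after two equivalents of H2
Reagents that add atoms: none
Why: Catalytic hydrogenolysis of aryl benzyl ethers is faster than saturation of the isoflavone C2=C3 bond at 1 atm, the methyl ethers are inert, and removal of both benzyl groups gives the target.

**Compound list**
1 | pyrogallol (benzene-1,2,3-triol) | Oc1cccc(O)c1O | starting material
2 | 2-(2,3,4-trimethoxyphenyl)acetic acid | OC(=O)Cc1ccc(OC)c(OC)c1OC | starting material
3 | 1-(2,3,4-trihydroxyphenyl)-2-(2,3,4-trimethoxyphenyl)ethan-1-one | O=C(Cc1ccc(OC)c(OC)c1OC)c1ccc(O)c(O)c1O | intermediate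
4 | 1-[4-(benzyloxy)-2,3-dihydroxyphenyl]-2-(2,3,4-trimethoxyphenyl)ethan-1-one | O=C(Cc1ccc(OC)c(OC)c1OC)c1ccc(OCc2ccccc2)c(O)c1O | intermediate
5 | 1-[4-(benzyloxy)-2-hydroxy-3-(prop-2-en-1-yloxy)phenyl]-2-(2,3,4-trimethoxyphenyl)ethan-1-one | O=C(Cc1ccc(OC)c(OC)c1OC)c1ccc(OCc2ccccc2)c(OCC=C)c1O | intermediate
6 | 1-[2,4-bis(benzyloxy)-3-(prop-2-en-1-yloxy)phenyl]-2-(2,3,4-trimethoxyphenyl)ethan-1-one | O=C(Cc1ccc(OC)c(OC)c1OC)c1ccc(OCc2ccccc2)c(OCC=C)c1OCc1ccccc1 | intermediate
7 | 1-[2,4-bis(benzyloxy)-3-hydroxyphenyl]-2-(2,3,4-trimethoxyphenyl)ethan-1-one | O=C(Cc1ccc(OC)c(OC)c1OC)c1ccc(OCc2ccccc2)c(O)c1OCc1ccccc1 | intermediate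
8 | ethyl formate | CCOC=O | starting material
9 | (Z)-1-[2,4-bis(benzyloxy)-3-hydroxyphenyl]-3-hydroxy-2-(2,3,4-trimethoxyphenyl)prop-2-en-1-one | O=C(/C(=C\O)c1ccc(OC)c(OC)c1OC)c1ccc(OCc2ccccc2)c(O)c1OCc1ccccc1 | intermediate
10 | 5,7-bis(benzyloxy)-3-(2,3,4-trimethoxyphenyl)-8aH-chromene-4,6-dione (not isolated; transient C8a centre, racemic) | O=C1C(OCc2ccccc2)=CC2OC=C(c3ccc(OC)c(OC)c3OC)C(=O)C2=C1OCc1ccccc1 | intermediate
11 | 5,7-bis(benzyloxy)-6-hydroxy-3-(2,3,4-trimethoxyphenyl)-4H-chromen-4-one | COc1ccc(-c2coc3cc(OCc4ccccc4)c(O)c(OCc4ccccc4)c3c2=O)c(OC)c1OC | intermediate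
12 | 5,7-bis(benzyloxy)-6-methoxy-3-(2,3,4-trimethoxyphenyl)-4H-chromen-4-one | COc1ccc(-c2coc3cc(OCc4ccccc4)c(OC)c(OCc4ccccc4)c3c2=O)c(OC)c1OC | intermediate
13 | 5,7-dihydroxy-6-methoxy-3-(2,3,4-trimethoxyphenyl)-4H-chromen-4-one | COc1ccc(-c2coc3cc(O)c(OC)c(O)c3c2=O)c(OC)c1OC | target

Total step count: 9. Longest linear sequence: 9 steps (from 1 or 2 to 13).

**Steps most likely to fail**

1. **Step 7.**
   - What may go wrong: electron transfer from the enolate or ring B instead of the phenol; intermolecular coupling of phenoxyl radicals; loss of a benzyl group from the oxidised ring A; further oxidation of the product.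
   - Fallback (known chemistry, sets out from 7 and comes back at 12): the para C–H is turned into a leaving group instead of being oxidised.
   - NBS (1 equiv, MeCN, 0 °C) should brominate 7 para to the free phenol, the only open activated site of ring A. This gives 1-[2,4-bis(benzyloxy)-6-bromo-3-hydroxyphenyl]-2-(2,3,4-trimethoxyphenyl)ethan-1-one F1.
   - MeI/K2CO3 then caps the phenol, so that no phenoxide deactivates the later substitution. This gives 1-[2,4-bis(benzyloxy)-6-bromo-3-methoxyphenyl]-2-(2,3,4-trimethoxyphenyl)ethan-1-one F2.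
   - Claisen formylation (NaH, HCO2Et) gives (Z)-1-[2,4-bis(benzyloxy)-6-bromo-3-methoxyphenyl]-3-hydroxy-2-(2,3,4-trimethoxyphenyl)prop-2-en-1-one F3.
   - Intramolecular Ullmann-type O-arylation of its enolate (CuI, 1,10-phenanthroline, K2CO3, DMF, 100 °C) forms O1–C8a and delivers 12. This is the established chromone closure of 1-(2-haloaryl)-1,3-dicarbonyl compounds.

2. **Step 2.**
   - What may go wrong: poor discrimination between O4 and O3, with over-benzylation, and air oxidation of the triol under base.
   - Fallback (sets out from 2 and comes back at 7, replacing steps 1 to 5): both benzyl groups are placed on a symmetric resorcinol before ring A is desymmetrised, so no hydroxyl has to be told from another.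
   - Acid 2 is converted with 1,1'-carbonyldiimidazole and MeNH(OMe)·HCl into N-methoxy-N-methyl-2-(2,3,4-trimethoxyphenyl)acetamide F4.
   - Commercial 2,6-dihydroxyacetophenone is dibenzylated (BnBr, K2CO3, DMF) to 1-[2,6-bis(benzyloxy)phenyl]ethan-1-one F5.
   - Baeyer–Villiger oxidation (mCPBA, CH2Cl2) gives 2,6-bis(benzyloxy)phenyl acetate F6.
   - NBS in MeCN brominates para to one benzyloxy group and ortho to the other, giving 2,6-bis(benzyloxy)-3-bromophenyl acetate F7.
   - Methanolysis (K2CO3, MeOH) gives 2,6-bis(benzyloxy)-3-bromophenol F8.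
   - Deprotonation and bromine–lithium exchange (n-BuLi, 2 equiv, THF, −78 °C), followed by addition of F4, gives 7.

3. **Step 4.**
   - What may go wrong: sluggish O-alkylation of the chelated, hindered phenol, with competing C-benzylation through the deoxybenzoin enolate.
   - Fallback (sets out from 5 and comes back at 6): the chelate and the acidic methylene are both removed by temporarily lowering the oxidation level of C4.
   - NaBH4 (MeOH, 0 °C) reduces 5 to racemic 1-[4-(benzyloxy)-2-hydroxy-3-(prop-2-en-1-yloxy)phenyl]-2-(2,3,4-trimethoxyphenyl)ethan-1-ol F9.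
   - Its now ordinary phenol is benzylated chemoselectively over the secondary alcohol (BnBr, K2CO3, acetone). This gives racemic 1-[2,4-bis(benzyloxy)-3-(prop-2-en-1-yloxy)phenyl]-2-(2,3,4-trimethoxyphenyl)ethan-1-ol F10.
   - Dess–Martin periodinane (CH2Cl2, rt) restores the ketone, giving 6.

**Further compounds**
F1 | step 7 | 1-[2,4-bis(benzyloxy)-6-bromo-3-hydroxyphenyl]-2-(2,3,4-trimethoxyphenyl)ethan-1-one | O=C(Cc1ccc(OC)c(OC)c1OC)c1c(Br)cc(OCc2ccccc2)c(O)c1OCc1ccccc1
F2 | step 7 | 1-[2,4-bis(benzyloxy)-6-bromo-3-methoxyphenyl]-2-(2,3,4-trimethoxyphenyl)ethan-1-one | O=C(Cc1ccc(OC)c(OC)c1OC)c1c(Br)cc(OCc2ccccc2)c(OC)c1OCc1ccccc1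
F3 | step 7 | (Z)-1-[2,4-bis(benzyloxy)-6-bromo-3-methoxyphenyl]-3-hydroxy-2-(2,3,4-trimethoxyphenyl)prop-2-en-1-one | O=C(/C(=C\O)c1ccc(OC)c(OC)c1OC)c1c(Br)cc(OCc2ccccc2)c(OC)c1OCc1ccccc1
F4 | step 2 | N-methoxy-N-methyl-2-(2,3,4-trimethoxyphenyl)acetamide | CON(C)C(=O)Cc1ccc(OC)c(OC)c1OC
F5 | step 2 | 1-[2,6-bis(benzyloxy)phenyl]ethan-1-one | CC(=O)c1c(OCc2ccccc2)cccc1OCc1ccccc1
F6 | step 2 | 2,6-bis(benzyloxy)phenyl acetate | CC(=O)Oc1c(OCc2ccccc2)cccc1OCc1ccccc1
F7 | step 2 | 2,6-bis(benzyloxy)-3-bromophenyl acetate | CC(=O)Oc1c(OCc2ccccc2)ccc(Br)c1OCc1ccccc1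
F8 | step 2 | 2,6-bis(benzyloxy)-3-bromophenol | Oc1c(OCc2ccccc2)ccc(Br)c1OCc1ccccc1
F9 | step 4 | 1-[4-(benzyloxy)-2-hydroxy-3-(prop-2-en-1-yloxy)phenyl]-2-(2,3,4-trimethoxyphenyl)ethan-1-ol (racemic) | OC(Cc1ccc(OC)c(OC)c1OC)c1ccc(OCc2ccccc2)c(OCC=C)c1O
F10 | step 4 | 1-[2,4-bis(benzyloxy)-3-(prop-2-en-1-yloxy)phenyl]-2-(2,3,4-trimethoxyphenyl)ethan-1-ol (racemic) | OC(Cc1ccc(OC)c(OC)c1OC)c1ccc(OCc2ccccc2)c(OCC=C)c1OCc1ccccc1
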